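The data stem from a simulated flask for substances that don't exist.

Zeta, one of my two earlier runs, held 3.43 times the first nucleophile of the other, beta, but ended with 2.49 times its target, a smaller factor, so the target did not simply follow the charge, and I wanted to know what did before judging the two new flasks, midnight and autumn.

in all of them: starting material 0.50 M

| charge | first nucleophile | second nucleophile | protic impurity | remark | time |
|---|---|---|---|---|---|
| beta | 0.70 M | 0.50 M (fed, over 3.0 h) | 10 mM | run made earlier; the fed solution adds 0.20 times the starting volume |  |
| zeta | 2.4 M | 0.50 M (fed, over 3.0 h) | 10 mM | run made earlier; the fed solution adds 0.20 times the starting volume |  |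
| midnight | 0.500 M | 0.500 M (fed, over 3.0 h) | 10.0 mM | the fed solution adds 0.20 times the starting volume | 15 h |
| autumn | 2.00 M | 0.500 M | 10.0 mM | everything together at the start, the whole solution of second nucleophile included, so that from the start the volume is larger by 0.20 times the starting volume | 15 h |

- beta (time / h: target / %): 1.33: 8.4; 2.00: 12.7; 3.00: 13.8; 5.00: 15.0; 10.0: 15.8; 15.0: 14.3
- zeta (time / h: target / %): 1.33: 24.3; 2.00: 28.8; 3.00: 33.4; 5.00: 36.3; 10.0: 37.4; 15.0: 37.6

(standard deviation of a reading: 0.5 percentage points)

- charges are per starting volume, the dose included; the dosed solution carries all of it

- the winner by amount of target, in percent of the starting material charged; "neither" if no more than 2 percentage points parts them (midnight / autumn / neither)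
- how much target is there at the end, in percent of the starting material charged: midnight
- how much target is there at the end, in percent of the starting material charged: autumn

I first took as plateaus the mean of the last two readings of each run, 15.1 % for beta and 37.5 % for zeta. But were they plateaus? Reckoning with the fraction still to come, zeta at 5.00 h lacked 3.20 % of that final target, so I accepted the time asked as long enough.

Then I turned to the part that did not become target, since if first nucleophile competes with something independent of it, target over remainder should grow in proportion to its concentration. Beta gave 0.253 L mol⁻¹ and zeta 0.250 L mol⁻¹, two different flasks in agreement, so I took 0.252 L mol⁻¹ as the capture odds, meaning target over remainder per molar of first nucleophile, a selectivity factor.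

For midnight this gave 11.2 %. Could its modest charge of first nucleophile run short? That yield needs 11.2 % of the charge, so the objection fell. For autumn the same odds gave 33.5 %, but autumn carries the larger volume from the start, which puts its first nucleophile at 1.67 M. Counting that whole dilution against it gave 29.5 %. Both earlier runs were fed alike, so they could not tell me what the early second nucleophile costs, and I committed to the lower figure, which still beat midnight by more than 2 percentage points.

The forecast named autumn, with 12 % for midnight and 27 % for autumn, the latter “very uncertain, but still above midnight”, and lower than my figure.

Midnight ended at 11.1 % and autumn at 29.2 %, so the winner was autumn, and the mechanism behind them was this: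

    starting material + protic impurity → quenched substrate (k = 0.0130 L mol⁻¹ s⁻¹)
    starting material + intermediate → side product A (k = 4.40 × 10⁻⁵ L mol⁻¹ s⁻¹)
    starting material → intermediate (k = 1.90 × 10⁻⁴ s⁻¹)
    second nucleophile + intermediate → other capture product (k = 0.320 L mol⁻¹ s⁻¹)
    first nucleophile + intermediate → target (k = 0.200 L mol⁻¹ s⁻¹)
    intermediate → side product B (k = 3.40 × 10⁻⁵ s⁻¹)
    intermediate → solvolysis product (k = 0.630 s⁻¹)

Autumn's result means capture odds of 0.206 L mol⁻¹, lower than the 0.252 L mol⁻¹ of the fed runs. The gap between the flasks comes mainly from the difference in concentration of first nucleophile: with that difference taken away, so that autumn holds midnight's concentration, autumn gives 9.34 % of target in place of 29.2 %. Autumn's odds, applied to a neighbouring flask like autumn but with 3.4 M of first nucleophile, reckon to 41.2 %, and that flask holds 41.2 % of target.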